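**Retrosynthetic overview**
1. The target is opened in one operation to an acyclic (3R)-hydroperoxy (6S,7S)-epoxy (10S)-mesylate acid: the C3–OO group opens the oxirane at C6 (6-exo, inversion) to close the 1,2-dioxane first, and the freed C7–OH then displaces the C10 mesylate (5-exo, inversion) to close the oxolane.
2. The C3 peroxide stereocentre comes from an organocatalytic β-peroxidation of the C1–C3 (E)-enal with a masked hydroperoxide; C1 is then oxidised to the acid.
3. The C10 carbinol and the whole C11–C24 side chain come from a catalytic asymmetric addition of a trienyl Grignard reagent to a C10 aldehyde.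
4. The (6S,7S)-oxirane comes from Shi epoxidation of ethyl (4E)-nona-4,8-dienoate, itself made by Johnson–Claisen rearrangement of hepta-1,6-dien-3-ol.
5. The (Z,E)-diene comes from a Z-selective Wittig reaction of a 7-bromoheptyl ylide with (2E)-hepta-2,6-dienal; pent-4-enal feeds both branches.

Assumption: the three chiral controllers (L-fructose-derived Shi ketone, (S)-diphenylprolinol trimethylsilyl ether, the (S)-H8-BINOL ligand) are bought and not counted as steps; hydroperoxide 24 is not a catalogue item and is made in step 11.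

**Step 1**
Reactants: 1 pent-4-enal; 2 2-(triphenyl-λ5-phosphanylidene)acetaldehyde
Product: 3 (2E)-hepta-2,6-dienal
Conditions: toluene, 80 °C, 12 h
Reagents that add atoms: none
Why: Wittig olefination with a stabilised formyl ylide is E-selective and stops at the enal because the conjugated product is the poorer electrophile.

**Step 2**
Reactants: 4 1,7-dibromoheptane; 5 triphenylphosphane
Product: 6 (7-bromoheptyl)triphenylphosphonium bromide
Conditions: 4 (3 equiv), toluene, 110 °C, 24 h; salt filtered, washed with Et2O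
Reagents that add atoms: none
Why: SN2 quaternisation of the phosphane by a primary bromide; excess dibromide suppresses the bis-phosphonium salt.

**Step 3**
Reactants: 6 (7-bromoheptyl)triphenylphosphonium bromide; 3 (2E)-hepta-2,6-dienal
Product: 8 (5E,7Z)-14-bromotetradeca-1,5,7-triene, via phosphonium ylide 7 (not isolated)
Conditions: NaN(SiMe3)2 (1.0 equiv), THF, −78 °C; then 3, −78 → 0 °C
Reagents that add atoms: none
Why: Salt-free Wittig reaction of a non-stabilised ylide with an enal goes through the kinetic cis-oxaphosphetane, so the new alkene is Z while the existing E alkene is untouched.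

**Step 4**
Reactants: 1 pent-4-enal; 9 vinylmagnesium bromide (CH2=CHMgBr)
Product: 10 hepta-1,6-dien-3-ol (racemic)
Conditions: THF, −78 → 0 °C; then H2O/NH4Cl
Reagents that add atoms: none
Why: Grignard 1,2-addition to the aldehyde; the racemic carbinol centre is destroyed in step 5.

**Step 5**
Reactants: 10 hepta-1,6-dien-3-ol; 11 1,1,1-triethoxyethane
Product: 13 ethyl (4E)-nona-4,8-dienoate, via mixed ketene acetal 12 (not isolated)
Conditions: 11 (6 equiv), EtCO2H (5 mol%), 140 °C, EtOH distilled off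
Reagents that add atoms: none
Why: Johnson–Claisen [3,3]-sigmatropic rearrangement through a chair transition state with the butenyl group equatorial gives the E-γ,δ-unsaturated ester (the C6=C7 alkene of the target).

**Step 6**
Reactants: 13 ethyl (4E)-nona-4,8-dienoate
Product: 14 ethyl 3-[(2S,3S)-3-(but-3-en-1-yl)oxiran-2-yl]propanoate
Conditions: 1,2:4,5-di-O-isopropylidene-β-L-erythro-2,3-hexodiulo-2,6-pyranose (L-fructose-derived Shi ketone, 30 mol%), KHSO5 (as Oxone, 1.4 equiv), K2CO3, Bu4NHSO4 (cat.), MeCN/CH2(OMe)2/aq. Na2B4O7–Na2EDTA buffer (pH 10.5), 0 °C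
Reagents that add atoms: potassium peroxymonosulfate KHSO5, [K+].[O-]S(=O)(=O)OO
Why: Shi asymmetric epoxidation: the chiral dioxirane attacks the trans-disubstituted alkene through a spiro transition state to give the (S,S)-oxirane (C6 and C7 of the target), and the much slower monosubstituted alkene is left alone.

**Step 7**
Reactants: 14 ethyl 3-[(2S,3S)-3-(but-3-en-1-yl)oxiran-2-yl]propanoate
Product: 16 ethyl 3-[(2S,3S)-3-(3-oxopropyl)oxiran-2-yl]propanoate, via secondary ozonide 15 (not isolated)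
Conditions: O3, CH2Cl2, −78 °C; then PPh3, −78 → 23 °C
Reagents that add atoms: ozone, [O-][O+]=O
Why: Ozonolysis with reductive work-up cleaves the only remaining alkene to the C10 aldehyde; oxirane and ester are inert to ozone.

**Step 8**
Reactants: 8 (5E,7Z)-14-bromotetradeca-1,5,7-triene; 16 ethyl 3-[(2S,3S)-3-(3-oxopropyl)oxiran-2-yl]propanoate
Product: 18 ethyl 3-[(2S,3S)-3-[(3S,10Z,12E)-3-hydroxyheptadeca-10,12,16-trien-1-yl]oxiran-2-yl]propanoate, via Grignard reagent 17 (not isolated)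
Conditions: 8, Mg, THF, 40 °C; Ti(OiPr)4 (3 equiv), CH2Cl2, −78 °C; added over 2 h to 16, (S)-3-(3,5-diphenylphenyl)-5,5',6,6',7,7',8,8'-octahydro-1,1'-bi-2-naphthol (3 mol%), Ti(OiPr)4 (1 equiv), CH2Cl2, 0 °C; then H2O
Reagents that add atoms: none
Why: Catalytic asymmetric alkylation of an aldehyde by an alkyltitanium triisopropoxide (from the Grignard reagent and Ti(OiPr)4) under the chiral diol; the (S)-ligand delivers the alkyl group to the Si face (the sense that turns benzaldehyde into (S)-1-phenylpropan-1-ol), setting the 3S carbinol (C10 of the target), and the organotitanium species ignores ester and oxirane.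

**Step 9**
Reactants: 18 ethyl 3-[(2S,3S)-3-[(3S,10Z,12E)-3-hydroxyheptadeca-10,12,16-trien-1-yl]oxiran-2-yl]propanoate
Product: 19 ethyl 3-[(2S,3S)-3-[(3S,10Z,12E)-3-(methanesulfonyloxy)heptadeca-10,12,16-trien-1-yl]oxiran-2-yl]propanoate
Conditions: MsCl (1.3 equiv), NEt3 (2 equiv), CH2Cl2, −20 → 0 °C
Reagents that add atoms: methanesulfonyl chloride, CS(=O)(=O)Cl
Why: O-Sulfonylation forms only the O–S bond, so the 3S centre is retained; it also stops the alcohol from opening the oxirane prematurely.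

**Step 10**
Reactants: 19 ethyl 3-[(2S,3S)-3-[(3S,10Z,12E)-3-(methanesulfonyloxy)heptadeca-10,12,16-trien-1-yl]oxiran-2-yl]propanoate; 2 2-(triphenyl-λ5-phosphanylidene)acetaldehyde
Product: 21 (2E)-5-[(2S,3S)-3-[(3S,10Z,12E)-3-(methanesulfonyloxy)heptadeca-10,12,16-trien-1-yl]oxiran-2-yl]pent-2-enal, via epoxy aldehyde 20 (not isolated)
Conditions: iBu2AlH (1.05 equiv), CH2Cl2, −78 °C, 1 h; MeOH (0.1 equiv); then 2 (1.5 equiv), −78 → 23 °C, 16 h; aq. KNaC4H4O6
Reagents that add atoms: none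
Why: Partial ester reduction gives a tetrahedral aluminium hemiacetal that releases aldehyde 20 on warming, where it is trapped by the stabilised ylide in an E-selective Wittig reaction; mesylate, oxirane and alkenes do not react.

**Step 11**
Reactants: 22 2,3-dimethylbut-2-ene
Product: 24 2-hydroperoxy-2-methoxypropane, via acetone O-oxide 23 (not isolated)
Conditions: O3, CH2Cl2/MeOH (4:1), −78 °C; N2 purge; used as a titrated solution
Reagents that add atoms: ozone, [O-][O+]=O; methanol, CO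
Why: Ozonolysis in methanol: the Criegee carbonyl oxide is captured by MeOH to give the α-methoxy hydroperoxide, whose adducts are acid-labile monoperoxyketals.

**Step 12**
Reactants: 21 (2E)-5-[(2S,3S)-3-[(3S,10Z,12E)-3-(methanesulfonyloxy)heptadeca-10,12,16-trien-1-yl]oxiran-2-yl]pent-2-enal; 24 2-hydroperoxy-2-methoxypropane
Product: 25 (3R)-3-[(2-methoxypropan-2-yl)peroxy]-5-[(2S,3S)-3-[(3S,10Z,12E)-3-(methanesulfonyloxy)heptadeca-10,12,16-trien-1-yl]oxiran-2-yl]pentanal
Conditions: 24 (2 equiv), (S)-2-[diphenyl(trimethylsilyloxy)methyl]pyrrolidine (20 mol%), PhCO2H (10 mol%), toluene, 0 °C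
Reagents that add atoms: none
Why: Iminium-catalysed enantioselective oxa-Michael addition (β-peroxidation) of a hydroperoxide to an enal: on the s-trans (E)-iminium ion the (S)-diarylmethyl silyl ether arm blocks one face, so 24 adds to the other face of C3 and gives the 3R peroxide.

**Step 13**
Reactants: 25 (3R)-3-[(2-methoxypropan-2-yl)peroxy]-5-[(2S,3S)-3-[(3S,10Z,12E)-3-(methanesulfonyloxy)heptadeca-10,12,16-trien-1-yl]oxiran-2-yl]pentanal
Product: 26 (3R)-3-[(2-methoxypropan-2-yl)peroxy]-5-[(2S,3S)-3-[(3S,10Z,12E)-3-(methanesulfonyloxy)heptadeca-10,12,16-trien-1-yl]oxiran-2-yl]pentanoic acid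
Conditions: NaClO2 (3 equiv), NaH2PO4 (3 equiv), 2-methylbut-2-ene (20 equiv), t-BuOH/H2O (4:1), 0 °C, 1 h
Reagents that add atoms: sodium chlorite NaClO2, [Na+].[O-]Cl=O
Why: Pinnick oxidation: chlorous acid oxidises only the aldehyde, 2-methylbut-2-ene removes HOCl so the diene and the peroxide are spared, and no stereocentre is touched.

**Step 14**
Reactants: 26 (3R)-3-[(2-methoxypropan-2-yl)peroxy]-5-[(2S,3S)-3-[(3S,10Z,12E)-3-(methanesulfonyloxy)heptadeca-10,12,16-trien-1-yl]oxiran-2-yl]pentanoic acid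
Product: 29 2-[(3R,6R)-6-[(2S,5R)-5-[(7Z,9E)-tetradeca-7,9,13-trien-1-yl]oxolan-2-yl]-1,2-dioxan-3-yl]acetic acid, via hydroperoxy epoxy mesylate 27 (not isolated), via dioxanyl hydroxy mesylate 28 (not isolated)
Conditions: pyridinium p-toluenesulfonate (20 mol%), CH2Cl2/(CF3)2CHOH/H2O (80:20:1), 0 → 23 °C, 3 h; then 2,6-lutidine (2 equiv), 40 °C, 12 h, same flask
Reagents that add atoms: none
Why: Proposed new method: mild acid first hydrolyses the monoperoxyketal to hydroperoxide 27 (acetal hydrolysis), whose terminal oxygen opens the hydrogen-bond-activated trans-oxirane 6-exo at C6 with inversion (closest known type: acid-promoted intramolecular hydroperoxide–epoxide cyclisation to 1,2-dioxanes), and the C7 hydroxyl so released displaces the C10 mesylate 5-exo-tet with inversion (closest known type: cyclisation of 4-hydroxyalkyl sulfonates to oxolanes), so 6R, 7S (retained) and 10R follow stereospecifically from the (6S,7S)-oxirane and the 10S mesylate while 3R is carried through.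

**Compound list**
1 | pent-4-enal | C=CCCC=O | starting material
2 | 2-(triphenyl-λ5-phosphanylidene)acetaldehyde | O=CC=P(c1ccccc1)(c1ccccc1)c1ccccc1 | starting material
3 | (2E)-hepta-2,6-dienal | C=CCC/C=C/C=O | intermediate
4 | 1,7-dibromoheptane | BrCCCCCCCBr | starting material
5 | triphenylphosphane | c1ccc(cc1)P(c1ccccc1)c1ccccc1 | starting material
6 | (7-bromoheptyl)triphenylphosphonium bromide | BrCCCCCCC[P+](c1ccccc1)(c1ccccc1)c1ccccc1.[Br-] | intermediate
7 | (7-bromoheptylidene)triphenyl-λ5-phosphane (ylide, not isolated) | BrCCCCCCC=P(c1ccccc1)(c1ccccc1)c1ccccc1 | intermediate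
8 | (5E,7Z)-14-bromotetradeca-1,5,7-triene | C=CCC/C=C/C=C\CCCCCCBr | intermediate
9 | vinylmagnesium bromide, CH2=CHMgBr | C=C[Mg]Br | starting material
10 | hepta-1,6-dien-3-ol (racemic) | C=CCCC(O)C=C | intermediate
11 | 1,1,1-triethoxyethane | CCOC(C)(OCC)OCC | starting material
12 | 3-[(1-ethoxyethenyl)oxy]hepta-1,6-diene (not isolated) | C=CCCC(OC(=C)OCC)C=C | intermediate
13 | ethyl (4E)-nona-4,8-dienoate | CCOC(=O)CC/C=C/CCC=C | intermediate
14 | ethyl 3-[(2S,3S)-3-(but-3-en-1-yl)oxiran-2-yl]propanoate | CCOC(=O)CC[C@@H]1O[C@H]1CCC=C | intermediate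
15 | ethyl 3-[(2S,3S)-3-[2-(1,2,4-trioxolan-3-yl)ethyl]oxiran-2-yl]propanoate (ozonide, both epimers, not isolated) | CCOC(=O)CC[C@@H]1O[C@H]1CCC1OCOO1 | intermediate
16 | ethyl 3-[(2S,3S)-3-(3-oxopropyl)oxiran-2-yl]propanoate | CCOC(=O)CC[C@@H]1O[C@H]1CCC=O | intermediate
17 | (7Z,9E)-tetradeca-7,9,13-trien-1-ylmagnesium bromide, RMgBr (not isolated) | C=CCC/C=C/C=C\CCCCCC[Mg]Br | intermediate
18 | ethyl 3-[(2S,3S)-3-[(3S,10Z,12E)-3-hydroxyheptadeca-10,12,16-trien-1-yl]oxiran-2-yl]propanoate | CCOC(=O)CC[C@@H]1O[C@H]1CC[C@@H](O)CCCCCC/C=C\C=C\CCC=C | intermediate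
19 | ethyl 3-[(2S,3S)-3-[(3S,10Z,12E)-3-(methanesulfonyloxy)heptadeca-10,12,16-trien-1-yl]oxiran-2-yl]propanoate | CCOC(=O)CC[C@@H]1O[C@H]1CC[C@@H](OS(C)(=O)=O)CCCCCC/C=C\C=C\CCC=C | intermediate
20 | 3-[(2S,3S)-3-[(3S,10Z,12E)-3-(methanesulfonyloxy)heptadeca-10,12,16-trien-1-yl]oxiran-2-yl]propanal (not isolated) | O=CCC[C@@H]1O[C@H]1CC[C@@H](OS(C)(=O)=O)CCCCCC/C=C\C=C\CCC=C | intermediate
21 | (2E)-5-[(2S,3S)-3-[(3S,10Z,12E)-3-(methanesulfonyloxy)heptadeca-10,12,16-trien-1-yl]oxiran-2-yl]pent-2-enal | O=C/C=C/CC[C@@H]1O[C@H]1CC[C@@H](OS(C)(=O)=O)CCCCCC/C=C\C=C\CCC=C | intermediate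
22 | 2,3-dimethylbut-2-ene | CC(C)=C(C)C | starting material
23 | propan-2-one O-oxide (carbonyl oxide, not isolated) | CC(C)=[O+][O-] | intermediate
24 | 2-hydroperoxy-2-methoxypropane | COC(C)(C)OO | intermediate
25 | (3R)-3-[(2-methoxypropan-2-yl)peroxy]-5-[(2S,3S)-3-[(3S,10Z,12E)-3-(methanesulfonyloxy)heptadeca-10,12,16-trien-1-yl]oxiran-2-yl]pentanal | O=CC[C@H](OOC(C)(C)OC)CC[C@@H]1O[C@H]1CC[C@@H](OS(C)(=O)=O)CCCCCC/C=C\C=C\CCC=C | intermediate
26 | (3R)-3-[(2-methoxypropan-2-yl)peroxy]-5-[(2S,3S)-3-[(3S,10Z,12E)-3-(methanesulfonyloxy)heptadeca-10,12,16-trien-1-yl]oxiran-2-yl]pentanoic acid | OC(=O)C[C@H](OOC(C)(C)OC)CC[C@@H]1O[C@H]1CC[C@@H](OS(C)(=O)=O)CCCCCC/C=C\C=C\CCC=C | intermediate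
27 | (3R)-3-hydroperoxy-5-[(2S,3S)-3-[(3S,10Z,12E)-3-(methanesulfonyloxy)heptadeca-10,12,16-trien-1-yl]oxiran-2-yl]pentanoic acid (not isolated) | OC(=O)C[C@H](OO)CC[C@@H]1O[C@H]1CC[C@@H](OS(C)(=O)=O)CCCCCC/C=C\C=C\CCC=C | intermediate
28 | 2-[(3R,6R)-6-[(1S,4S,11Z,13E)-1-hydroxy-4-(methanesulfonyloxy)octadeca-11,13,17-trien-1-yl]-1,2-dioxan-3-yl]acetic acid (not isolated) | OC(=O)C[C@H]1CC[C@H]([C@@H](O)CC[C@@H](OS(C)(=O)=O)CCCCCC/C=C\C=C\CCC=C)OO1 | intermediate
29 | 2-[(3R,6R)-6-[(2S,5R)-5-[(7Z,9E)-tetradeca-7,9,13-trien-1-yl]oxolan-2-yl]-1,2-dioxan-3-yl]acetic acid | C=CCC/C=C/C=C\CCCCCC[C@@H]1CC[C@@H]([C@H]2CC[C@H](CC(=O)O)OO2)O1 | target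

**Totals**
Total step count: 14.
Longest linear sequence: 10 steps (pent-4-enal 1 through steps 4, 5, 6, 7, 8, 9, 10, 12, 13, 14).

**Three steps most likely to fail**

Step 14 (double ring closure). The risks are 7-endo opening of the oxirane, acid-induced fragmentation of the secondary hydroperoxide, and slow or eliminative closure of the oxolane. Fallback, from 26 back to 29: the two closures are separated and run under anionic activation on a protected acid. Methylation of 26 with Me3SiCHN2 gives methyl (3R)-3-[(2-methoxypropan-2-yl)peroxy]-5-[(2S,3S)-3-[(3S,10Z,12E)-3-(methanesulfonyloxy)heptadeca-10,12,16-trien-1-yl]oxiran-2-yl]pentanoate F7. Pyridinium p-toluenesulfonate in MeOH at 0 °C frees the hydroperoxide methyl (3R)-3-hydroperoxy-5-[(2S,3S)-3-[(3S,10Z,12E)-3-(methanesulfonyloxy)heptadeca-10,12,16-trien-1-yl]oxiran-2-yl]pentanoate F8. Cs2CO3 in CF3CH2OH at 0 °C lets the peroxide anion open the oxirane 6-exo to the isolable dioxane alcohol methyl 2-[(3R,6R)-6-[(1S,4S,11Z,13E)-1-hydroxy-4-(methanesulfonyloxy)octadeca-11,13,17-trien-1-yl]-1,2-dioxan-3-yl]acetate F9. K2CO3 in MeOH then closes the oxolane by alkoxide displacement of the mesylate to give the methyl ester of the target F6, and LiOH in aqueous THF returns to 29.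

Step 12 (asymmetric β-peroxidation). The risks are epoxidation of the enal through attack of the enamine on the O–O bond, modest enantioselectivity, and retro-oxa-Michael loss of the peroxide. Fallback, from 19 back to 29: the peroxide is brought in at C6 instead of C3 and C3 is set by ring closure. The same iBu2AlH reduction of 19 followed by methyl (triphenyl-λ5-phosphanylidene)acetate gives methyl (2E)-5-[(2S,3S)-3-[(3S,10Z,12E)-3-(methanesulfonyloxy)heptadeca-10,12,16-trien-1-yl]oxiran-2-yl]pent-2-enoate F4. Anhydrous H2O2 in (CF3)2CHOH/Et2O at 0 °C makes the oxirane oxygen displace the mesylate 5-exo, and H2O2 opens the resulting bicyclic epoxonium ion at the exocyclic carbon C6 with inversion. This gives methyl (2E,6R)-6-hydroperoxy-6-[(2S,5R)-5-[(7Z,9E)-tetradeca-7,9,13-trien-1-yl]oxolan-2-yl]hex-2-enoate F5; attack at C7 is the loss channel. Et2NH in CF3CH2OH then closes the dioxane by 6-exo oxa-Michael addition through a chair with both substituents equatorial, giving methyl 2-[(3R,6R)-6-[(2S,5R)-5-[(7Z,9E)-tetradeca-7,9,13-trien-1-yl]oxolan-2-yl]-1,2-dioxan-3-yl]acetate F6. LiOH in aqueous THF gives 29.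

Step 8 (asymmetric alkyl addition). The risks are incomplete facial control with an unbranched aldehyde and opening of the oxirane by the titanium alkoxide formed. Fallback, from 14 back to 18: the carbinol is taken from a resolved terminal epoxide instead of an aldehyde. mCPBA epoxidises the terminal alkene of 14 to ethyl 3-[(2S,3S)-3-[2-(oxiran-2-yl)ethyl]oxiran-2-yl]propanoate F1 (1:1 at the new oxirane). Hydrolytic kinetic resolution with (R,R)-(salen)Co(OAc) (trivalent cobalt; the enantiomer that leaves (R)-alkyloxiranes untouched) and 0.55 equiv H2O leaves ethyl 3-[(2S,3S)-3-[2-[(2R)-oxiran-2-yl]ethyl]oxiran-2-yl]propanoate F2. The other epimer is removed as the diol ethyl 3-[(2S,3S)-3-[(3S)-3,4-dihydroxybutyl]oxiran-2-yl]propanoate F3. Grignard reagent 17 with CuI (10 mol%) in THF at −40 °C opens F2 at its CH2 terminus, far faster than the trans-disubstituted oxirane or the ester react, to give 18.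

**Further compounds**
F1 | step 8 | ethyl 3-[(2S,3S)-3-[2-(oxiran-2-yl)ethyl]oxiran-2-yl]propanoate (both epimers at the new oxirane) | CCOC(=O)CC[C@@H]1O[C@H]1CCC1CO1
F2 | step 8 | ethyl 3-[(2S,3S)-3-[2-[(2R)-oxiran-2-yl]ethyl]oxiran-2-yl]propanoate | CCOC(=O)CC[C@@H]1O[C@H]1CC[C@@H]1CO1
F3 | step 8 | ethyl 3-[(2S,3S)-3-[(3S)-3,4-dihydroxybutyl]oxiran-2-yl]propanoate | CCOC(=O)CC[C@@H]1O[C@H]1CC[C@H](O)CO
F4 | step 12 | methyl (2E)-5-[(2S,3S)-3-[(3S,10Z,12E)-3-(methanesulfonyloxy)heptadeca-10,12,16-trien-1-yl]oxiran-2-yl]pent-2-enoate | COC(=O)/C=C/CC[C@@H]1O[C@H]1CC[C@@H](OS(C)(=O)=O)CCCCCC/C=C\C=C\CCC=C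
F5 | step 12 | methyl (2E,6R)-6-hydroperoxy-6-[(2S,5R)-5-[(7Z,9E)-tetradeca-7,9,13-trien-1-yl]oxolan-2-yl]hex-2-enoate | COC(=O)/C=C/CC[C@@H](OO)[C@@H]1CC[C@@H](CCCCCC/C=C\C=C\CCC=C)O1
F6 | step 12 | methyl 2-[(3R,6R)-6-[(2S,5R)-5-[(7Z,9E)-tetradeca-7,9,13-trien-1-yl]oxolan-2-yl]-1,2-dioxan-3-yl]acetate | COC(=O)C[C@H]1CC[C@H]([C@@H]2CC[C@@H](CCCCCC/C=C\C=C\CCC=C)O2)OO1
F7 | step 14 | methyl (3R)-3-[(2-methoxypropan-2-yl)peroxy]-5-[(2S,3S)-3-[(3S,10Z,12E)-3-(methanesulfonyloxy)heptadeca-10,12,16-trien-1-yl]oxiran-2-yl]pentanoate | COC(=O)C[C@H](OOC(C)(C)OC)CC[C@@H]1O[C@H]1CC[C@@H](OS(C)(=O)=O)CCCCCC/C=C\C=C\CCC=C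
F8 | step 14 | methyl (3R)-3-hydroperoxy-5-[(2S,3S)-3-[(3S,10Z,12E)-3-(methanesulfonyloxy)heptadeca-10,12,16-trien-1-yl]oxiran-2-yl]pentanoate | COC(=O)C[C@H](OO)CC[C@@H]1O[C@H]1CC[C@@H](OS(C)(=O)=O)CCCCCC/C=C\C=C\CCC=C
F9 | step 14 | methyl 2-[(3R,6R)-6-[(1S,4S,11Z,13E)-1-hydroxy-4-(methanesulfonyloxy)octadeca-11,13,17-trien-1-yl]-1,2-dioxan-3-yl]acetate | COC(=O)C[C@H]1CC[C@H]([C@@H](O)CC[C@@H](OS(C)(=O)=O)CCCCCC/C=C\C=C\CCC=C)OO1
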